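**Retrosynthetic overview**

1. Dihydrocurcumin 15 comes from its bis(tert-butyldimethylsilyl) ether 14; the two aryl silyl ethers are removed last.
2. 14 is cut at C4–C5 (chain numbered as hept-1-ene-3,5-dione). This bond is made by a decarboxylative Claisen union that copies the presumed curcumin-synthase step: the feruloyl diketide acid 8 (CO2H on the future C4) is acylated by the dihydroferuloyl imidazolide 12.
3. 8 comes from feruloyl chloride 4 and bis(trimethylsilyl) malonate 5 (the diketide-synthase step in the flask); 12 comes from dihydroferulic acid 9.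
4. Enabling feature: the open-chain 1,3-diketone O=C3–C4H2–C5=O. C4 lies between two carbonyls, so a carboxyl group placed on C4 activates it for acylation by the C5 acyl donor and then leaves as CO2.
5. Rings: none is formed. Both 4-hydroxy-3-methoxyphenyl rings are bought intact, and the E C1=C2 alkene comes from ferulic acid.

Key step: step 6

Remark on the chemistry: it is assumed that dihydrocurcumin arises biosynthetically like curcumin, with a dihydroferuloyl unit in place of one feruloyl unit. All β-dicarbonyl compounds are drawn as keto tautomers; the doubly acylated methine of 13 is configurationally labile and drawn without configuration.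

**Route**

Step 1
Reactants: 1 (E)-ferulic acid
Product: 3 (E)-3-[4-(tert-butyldimethylsilyloxy)-3-methoxyphenyl]prop-2-enoic acid, via bis-silylated ferulic acid 2 (not isolated)
Conditions: TBSCl (2.5 equiv), imidazole (5 equiv), DMF, rt; then AcOH–THF–H2O (3:1:1), rt
Reagents that add atoms: tert-butyldimethylsilyl chloride, CC(C)(C)[Si](C)(C)Cl
Why: Standard silylation caps phenol and acid, and the much more labile silyl ester should then be hydrolysed selectively by aqueous acetic acid while the aryl silyl ether and the E alkene stay intact.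

Step 2
Reactants: 3 (E)-3-[4-(tert-butyldimethylsilyloxy)-3-methoxyphenyl]prop-2-enoic acid
Product: 4 (E)-3-[4-(tert-butyldimethylsilyloxy)-3-methoxyphenyl]prop-2-enoyl chloride
Conditions: (COCl)2 (1.3 equiv), DMF (cat.), CH2Cl2, 0 °C to rt; evaporation with toluene, crude product used at once
Reagents that add atoms: oxalyl chloride, ClC(=O)C(=O)Cl
Why: Acid chloride formation through the Vilsmeier-type chloroiminium catalyst runs at or below room temperature, where the aryl silyl ether and the E alkene should persist.

Step 3
Reactants: 4 (E)-3-[4-(tert-butyldimethylsilyloxy)-3-methoxyphenyl]prop-2-enoyl chloride; 5 bis(trimethylsilyl) malonate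
Product: 8 (E)-5-[4-(tert-butyldimethylsilyloxy)-3-methoxyphenyl]-3-oxopent-4-enoic acid, via silyl acylmalonate 6 (not isolated), via acylmalonic acid 7 (not isolated)
Conditions: 5 (1.2 equiv), Et3N (2.2 equiv), LiBr (1.3 equiv), MeCN, 0 °C; then 4, 0 °C to rt; then cold 0.5 M aq. HCl, extraction below 20 °C; acid stored at −20 °C and used within a day
Reagents that add atoms: none
Why: Soft-enolisation C-acylation of the silyl malonate by the acid chloride, then hydrolysis of the two silyl esters, gives an acylmalonic acid that loses one CO2 spontaneously to the β-keto acid (malonate acylation with decarboxylation, the chemical copy of the diketide-synthase step); the cold work-up should hold back the second decarboxylation.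

Step 4
Reactants: 9 dihydroferulic acid
Product: 11 3-[4-(tert-butyldimethylsilyloxy)-3-methoxyphenyl]propanoic acid, via bis-silylated dihydroferulic acid 10 (not isolated)
Conditions: TBSCl (2.5 equiv), imidazole (5 equiv), DMF, rt; then AcOH–THF–H2O (3:1:1), rt
Reagents that add atoms: tert-butyldimethylsilyl chloride, CC(C)(C)[Si](C)(C)Cl
Why: Same silylation and selective silyl ester hydrolysis as in step 1, on a substrate without the alkene.

Step 5
Reactants: 11 3-[4-(tert-butyldimethylsilyloxy)-3-methoxyphenyl]propanoic acid
Product: 12 3-[4-(tert-butyldimethylsilyloxy)-3-methoxyphenyl]-1-(imidazol-1-yl)propan-1-one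
Conditions: 1,1'-carbonyldiimidazole (1.0 equiv), THF, rt, until CO2 evolution stops; evaporation, crude imidazolide used at once
Reagents that add atoms: 1,1'-carbonyldiimidazole, O=C(n1ccnc1)n1ccnc1
Why: Azolide formation from a carboxylic acid and carbonyldiimidazole is driven by loss of CO2 and needs no acid or base that could touch the silyl ether.

Step 6
Reactants: 8 (E)-5-[4-(tert-butyldimethylsilyloxy)-3-methoxyphenyl]-3-oxopent-4-enoic acid; 12 3-[4-(tert-butyldimethylsilyloxy)-3-methoxyphenyl]-1-(imidazol-1-yl)propan-1-one
Product: 14 (E)-1,7-bis[4-(tert-butyldimethylsilyloxy)-3-methoxyphenyl]hept-1-ene-3,5-dione, via diacylacetic acid 13 (not isolated)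
Conditions: 8 (1.3 equiv), MgCl2 (1.5 equiv), Et3N (3 equiv), MeCN–THF, 0 °C to rt, 1 h; then 12 (1.0 equiv) in THF, rt, 16 h; then 1 M aq. HCl, 0 °C to rt until CO2 evolution stops
Reagents that add atoms: none
Why: Proposed new method: MgCl2/Et3N soft enolisation should convert β-keto acid 8 into its magnesium enolate–carboxylate chelate, whose C2 attacks the carbonyl of imidazolide 12 and expels imidazole to give the magnesium chelate of diacylacetic acid 13; acidification then releases CO2 through the usual six-membered hydrogen-bonded transition state and leaves the 1,3-diketone. The closest known reaction type is the Masamune–Brooks decarboxylative Claisen condensation of magnesium malonate half-esters with acyl imidazolides, together with the MgCl2/Et3N C-acylation of β-keto esters; what is new is a free β-keto acid serving as the carboxyl-activated ketone enolate, which is what curcumin synthase does with the diketide acid and an acyl thioester. No ring is closed and no stereocentre is created; the E alkene of 8 is not touched by the mild base and is carried through. The step needs C- over O-acylation, which magnesium chelation of the 1,3-dioxygenated enolate should secure, and single acylation, which should follow because 13 is held as an unreactive delocalised tricarbonyl chelate. It also needs acylation to outrun protodecarboxylation of 8, which the dianionic chelate should resist at room temperature; the substrate helps by having only one enolisable carbon (C4 of 8 is vinylic) and silyl-capped phenols that cannot compete for the acyl donor.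

Step 7
Reactants: 14 (E)-1,7-bis[4-(tert-butyldimethylsilyloxy)-3-methoxyphenyl]hept-1-ene-3,5-dione
Product: 15 dihydrocurcumin
Conditions: Bu4NF (2.4 equiv), AcOH (2.4 equiv), THF, 0 °C; NaH2PO4 buffer (pH 5) work-up
Reagents that add atoms: none
Why: Fluoride-induced cleavage of the two aryl Si–O bonds (silyl ether deprotection), buffered with acetic acid so that the base-sensitive enone–diketone is never exposed to free phenolate or enolate for long.

**Compound list**

1 | (E)-ferulic acid, (E)-3-(4-hydroxy-3-methoxyphenyl)prop-2-enoic acid | COc1cc(/C=C/C(=O)O)ccc1O | starting material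
2 | tert-butyldimethylsilyl (E)-3-[4-(tert-butyldimethylsilyloxy)-3-methoxyphenyl]prop-2-enoate | COc1cc(/C=C/C(=O)O[Si](C)(C)C(C)(C)C)ccc1O[Si](C)(C)C(C)(C)C | intermediate
3 | (E)-3-[4-(tert-butyldimethylsilyloxy)-3-methoxyphenyl]prop-2-enoic acid | COc1cc(/C=C/C(=O)O)ccc1O[Si](C)(C)C(C)(C)C | intermediate
4 | (E)-3-[4-(tert-butyldimethylsilyloxy)-3-methoxyphenyl]prop-2-enoyl chloride | COc1cc(/C=C/C(=O)Cl)ccc1O[Si](C)(C)C(C)(C)C | intermediate
5 | bis(trimethylsilyl) malonate | C[Si](C)(C)OC(=O)CC(=O)O[Si](C)(C)C | starting material
6 | bis(trimethylsilyl) 2-{(E)-3-[4-(tert-butyldimethylsilyloxy)-3-methoxyphenyl]prop-2-enoyl}propanedioate | COc1cc(/C=C/C(=O)C(C(=O)O[Si](C)(C)C)C(=O)O[Si](C)(C)C)ccc1O[Si](C)(C)C(C)(C)C | intermediate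
7 | 2-{(E)-3-[4-(tert-butyldimethylsilyloxy)-3-methoxyphenyl]prop-2-enoyl}propanedioic acid | COc1cc(/C=C/C(=O)C(C(=O)O)C(=O)O)ccc1O[Si](C)(C)C(C)(C)C | intermediate
8 | (E)-5-[4-(tert-butyldimethylsilyloxy)-3-methoxyphenyl]-3-oxopent-4-enoic acid | COc1cc(/C=C/C(=O)CC(=O)O)ccc1O[Si](C)(C)C(C)(C)C | intermediate
9 | dihydroferulic acid, 3-(4-hydroxy-3-methoxyphenyl)propanoic acid | COc1cc(CCC(=O)O)ccc1O | starting material
10 | tert-butyldimethylsilyl 3-[4-(tert-butyldimethylsilyloxy)-3-methoxyphenyl]propanoate | COc1cc(CCC(=O)O[Si](C)(C)C(C)(C)C)ccc1O[Si](C)(C)C(C)(C)C | intermediate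
11 | 3-[4-(tert-butyldimethylsilyloxy)-3-methoxyphenyl]propanoic acid | COc1cc(CCC(=O)O)ccc1O[Si](C)(C)C(C)(C)C | intermediate
12 | 3-[4-(tert-butyldimethylsilyloxy)-3-methoxyphenyl]-1-(imidazol-1-yl)propan-1-one | COc1cc(CCC(=O)n2ccnc2)ccc1O[Si](C)(C)C(C)(C)C | intermediate
13 | (E)-5-[4-(tert-butyldimethylsilyloxy)-3-methoxyphenyl]-2-{3-[4-(tert-butyldimethylsilyloxy)-3-methoxyphenyl]propanoyl}-3-oxopent-4-enoic acid | COc1cc(/C=C/C(=O)C(C(=O)O)C(=O)CCc2ccc(O[Si](C)(C)C(C)(C)C)c(OC)c2)ccc1O[Si](C)(C)C(C)(C)C | intermediate
14 | (E)-1,7-bis[4-(tert-butyldimethylsilyloxy)-3-methoxyphenyl]hept-1-ene-3,5-dione | COc1cc(/C=C/C(=O)CC(=O)CCc2ccc(O[Si](C)(C)C(C)(C)C)c(OC)c2)ccc1O[Si](C)(C)C(C)(C)C | intermediate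
15 | dihydrocurcumin, (E)-1,7-bis(4-hydroxy-3-methoxyphenyl)hept-1-ene-3,5-dione | COc1cc(/C=C/C(=O)CC(=O)CCc2ccc(O)c(OC)c2)ccc1O | target

**Summary**

Total steps: 7. Longest linear sequence: 5 steps (steps 1, 2, 3, 6, 7).

Steps most likely to fail:

Step 6 (new method). The process at risk is protodecarboxylation of the chelated β-keto acid, or O-acylation, outrunning C-acylation. The fallback uses known chemistry throughout. It sets out from 8, which is decarboxylated on purpose (toluene, 80 °C) to (E)-4-[4-(tert-butyldimethylsilyloxy)-3-methoxyphenyl]but-3-en-2-one F1. The kinetic lithium enolate of F1 (LiN(SiMe3)2, THF, −78 °C, two equivalents of enolate per acyl donor) is then C-acylated with imidazolide 12 in a crossed Claisen condensation. Acidic work-up returns the route at 14.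

Step 3. The process at risk is the hydrolytic work-up running on to the second decarboxylation, or incomplete C-acylation of the silyl malonate. The fallback sets out from 4, which is condensed with the magnesium enolate of tert-butyl hydrogen malonate (MgCl2, Et3N, MeCN, 0 °C to rt; decarboxylative Claisen condensation of a malonate half-ester). This gives the storable ester tert-butyl (E)-5-[4-(tert-butyldimethylsilyloxy)-3-methoxyphenyl]-3-oxopent-4-enoate F2. Anhydrous acidolysis (CF3CO2H, CH2Cl2, 0 °C) just before use unmasks the acid without any aqueous step and returns the route at 8.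

Step 7. The process at risk is fluoride-triggered, base-induced retro-Claisen cleavage or autoxidation of the phenolate/enolate of the product. The fallback sets out from 14, whose diketone is first locked with BF3·OEt2 (CH2Cl2, rt) as the difluoroboron chelate of the bis-silyl ether F3. The silyl groups are then removed on this masked diketone (Bu4NF, AcOH, THF, 0 °C) to give the difluoroboron chelate of dihydrocurcumin F4. The chelate is finally opened with Na2C2O4 in aqueous MeOH at 60 °C, which returns the route at 15.

**Further compounds**

F1 | step 6 | (E)-4-[4-(tert-butyldimethylsilyloxy)-3-methoxyphenyl]but-3-en-2-one | COc1cc(/C=C/C(C)=O)ccc1O[Si](C)(C)C(C)(C)C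
F2 | step 3 | tert-butyl (E)-5-[4-(tert-butyldimethylsilyloxy)-3-methoxyphenyl]-3-oxopent-4-enoate | COc1cc(/C=C/C(=O)CC(=O)OC(C)(C)C)ccc1O[Si](C)(C)C(C)(C)C
F3 | step 7 | difluoroboron chelate of the bis-silyl ether, 2,2-difluoro-1,3,2-dioxaborinine from 14 | COc1cc(/C=C/C2=[O+][B-](F)(F)OC(CCc3ccc(O[Si](C)(C)C(C)(C)C)c(OC)c3)=C2)ccc1O[Si](C)(C)C(C)(C)C
F4 | step 7 | difluoroboron chelate of dihydrocurcumin | COc1cc(/C=C/C2=[O+][B-](F)(F)OC(CCc3ccc(O)c(OC)c3)=C2)ccc1O
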